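**Retrosynthetic overview**
- The target comes from its 12,14-diol by acetylation; the diol comes from a ten-membered triene ester by ester/ketone reduction, a second Sharpless epoxidation (D-(−)-tartrate, sets C1/C10) and MnO2 re-oxidation.
- Key step: the ten-membered ring is made from a cyclohexanone β-keto ester by a radical four-carbon ring expansion. The C5 vinyl radical adds to the C6 ketone (C5–C6 bond), the alkoxyl radical cleaves C1–C6, and the ester radical expels PhSO• to form C1=C10.
- The cyclohexanone carries the 8,11-epoxide from a first Sharpless epoxidation (L-(+)-tartrate, with S-oxidation); its side chain comes from Michael addition to acrolein and iodo-olefination.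
- The six-membered carbocycle is closed (C1–C10) by a thionium-ion cyclisation of a β-keto ester made from a lactol aldehyde and ethyl diazoacetate.
- The lactol aldehyde comes from a symmetric bis-allyl alcohol (methyl methacrylate + 2 allylMgBr); lactol closure on the cis arm fixes the C8=C11 geometry. Ring order: cyclohexanone, 8,11-epoxide, ten-membered ring, 1,10-epoxide.

Assumption: the target is taken exactly as the given SMILES, i.e. (1R,10R)-1,10-epoxide, (8S,11S)-8,11-epoxide and 4Z-enone, with locants C1–C10 = ring carbons in SMILES order (C1 bears CH2OAc, C5 bears CH3, C6 = C=O, C8 = spiro carbon), C11 = exocyclic epoxide carbon, C12 = its CH2O, C13 = its CH3, C14 = CH2O on C1, C15 = CH3 on C5; the same locants are used for the precursors.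

Step 1
Reactants: 1 methyl methacrylate; 2 allylmagnesium bromide
Product: 4 4-(prop-1-en-2-yl)hepta-1,6-dien-4-ol, via 2-methylhexa-1,5-dien-3-one 3 (not isolated)
Conditions: 2 (2.3 equiv), Et2O, −20 → 0 °C; H2O quench
Reagents that add atoms: none
Why: Double Grignard addition to the ester, allylmagnesium halides adding 1,2 both to the enoate and to ketone 3, gives the symmetric bis-allyl isopropenyl carbinol, which has no stereocentre.

Step 2
Reactants: 4 4-(prop-1-en-2-yl)hepta-1,6-dien-4-ol
Product: 6 2-methyl-3-(prop-2-en-1-yl)hexa-2,5-dien-1-ol, via trimethylsilyl ether 5 (not isolated)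
Conditions: Ph3SiOReO3 (2 mol%), BSA (1.2 equiv), Et2O, 0 °C; then K2CO3 (10 mol%), MeOH, 20 °C
Reagents that add atoms: none
Why: Rhenium-oxo-catalysed 1,3-allylic transposition ([3,3] shift of the perrhenate ester) moves OH to the primary terminus and the alkene into the tetrasubstituted position, silylation of the unhindered primary alcohol pulling the equilibrium over, and because both carbon arms are allyl groups no alkene geometry and no stereocentre arise.

Step 3
Reactants: 6 2-methyl-3-(prop-2-en-1-yl)hexa-2,5-dien-1-ol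
Product: 8 2-(2-hydroxy-5-methyl-3,6-dihydro-2H-pyran-4-yl)acetaldehyde (racemic lactol), via open-chain dialdehyde 7 (not isolated)
Conditions: OsO4 (2 mol%), NaIO4 (4.5 equiv), 2,6-lutidine, dioxane/H2O 3:1, 20 °C; crude product used directly
Reagents that add atoms: sodium periodate, [Na+].[O-]I(=O)(=O)=O; water, O
Why: Lemieux–Johnson oxidation cleaves the two vinyl groups while the hindered tetrasubstituted alkene is spared, and only the aldehyde arm cis to CH2OH can close to the six-membered lactol, which tells the two arms apart and fixes the later C8=C11 geometry (CH2O cis to C9, CH3 cis to C7), the lactol carbon being racemic and destroyed later.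

Step 4
Reactants: 8 2-(2-hydroxy-5-methyl-3,6-dihydro-2H-pyran-4-yl)acetaldehyde; 9 ethyl diazoacetate
Product: 10 ethyl 4-(2-hydroxy-5-methyl-3,6-dihydro-2H-pyran-4-yl)-3-oxobutanoate
Conditions: 9 (1.2 equiv), SnCl2 (10 mol%), CH2Cl2, 20 °C
Reagents that add atoms: none
Why: Roskamp homologation (Lewis-acid-promoted addition of the diazo ester to the free aldehyde, 1,2-hydride shift and loss of N2) gives the β-keto ester without touching the masked aldehyde and creates no stereocentre.

Step 5
Reactants: 10 ethyl 4-(2-hydroxy-5-methyl-3,6-dihydro-2H-pyran-4-yl)-3-oxobutanoate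
Product: 12 ethyl (4Z)-4-(1-hydroxypropan-2-ylidene)-2-oxo-6-(phenylsulfanyl)cyclohexane-1-carboxylate (racemic; C1/C6 isomer mixture), via thionium ion 11 (not isolated)
Conditions: PhSH (1.3 equiv), Sc(OTf)3 (10 mol%), 4 Å MS, CH2Cl2, 0 → 20 °C
Reagents that add atoms: thiophenol, Sc1ccccc1
Why: Proposed new method: Sc(OTf)3 turns the lactol into the cyclic S,O-acetal with PhSH and ring-opens it to thionium ion 11, which the enol of the β-keto ester attacks at C10 in a six-membered ring closure (closure through the cyclic oxocarbenium ion would need a bridgehead alkene and cannot compete), giving C1 and C10 as an inconsequential isomer mixture that is erased in step 9; the closest known reactions are the acid-catalysed aldehyde–thiol–1,3-dicarbonyl condensation and Pummerer-type thionium-ion cyclisations.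

Step 6
Reactants: 12 ethyl (4Z)-4-(1-hydroxypropan-2-ylidene)-2-oxo-6-(phenylsulfanyl)cyclohexane-1-carboxylate; 13 acrolein
Product: 14 ethyl (4Z)-4-(1-hydroxypropan-2-ylidene)-2-oxo-1-(3-oxopropyl)-6-(phenylsulfanyl)cyclohexane-1-carboxylate (isomer mixture)
Conditions: 13 (1.5 equiv), FeCl3·6H2O (5 mol%), CH2Cl2, 20 °C
Reagents that add atoms: none
Why: Iron-catalysed Michael addition of the cyclic β-keto ester to acrolein under neutral conditions builds the quaternary C1 without base, so the β-sulfanyl group cannot be lost by retro-Michael reaction, and the configuration of C1 is irrelevant.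

Step 7
Reactants: 14 ethyl (4Z)-4-(1-hydroxypropan-2-ylidene)-2-oxo-1-(3-oxopropyl)-6-(phenylsulfanyl)cyclohexane-1-carboxylate
Product: 15 ethyl (4Z)-4-(1-hydroxypropan-2-ylidene)-1-[(3Z)-4-iodopent-3-en-1-yl]-2-oxo-6-(phenylsulfanyl)cyclohexane-1-carboxylate (isomer mixture)
Conditions: Ph3P(Et)I (2.6 equiv), n-BuLi, THF, 20 °C; I2, −78 °C; NaN(SiMe3)2, −78 °C; then 14, −78 → −20 °C
Reagents that add atoms: ethyltriphenylphosphonium iodide, CC[P+](c1ccccc1)(c1ccccc1)c1ccccc1.[I-]; iodine, II
Why: Stork–Zhao iodo-Wittig olefination converts the aldehyde chemoselectively (the ketone is hindered and flanked by a quaternary carbon) into the (Z)-2-iodoalkene, whose geometry is unimportant because the derived vinyl radical inverts.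

Step 8
Reactants: 15 ethyl (4Z)-4-(1-hydroxypropan-2-ylidene)-1-[(3Z)-4-iodopent-3-en-1-yl]-2-oxo-6-(phenylsulfanyl)cyclohexane-1-carboxylate
Product: 16 ethyl (2S,3R)-2-(hydroxymethyl)-6-[(3Z)-4-iodopent-3-en-1-yl]-2-methyl-5-oxo-7-(phenylsulfinyl)-1-oxaspiro[2.5]octane-6-carboxylate (epoxide as in the target; isomer mixture at C6/C7/S; the 3R label only reflects the sulfur-bearing branch outranking the keto branch)
Conditions: Ti(OiPr)4 (30 mol%), L-(+)-DIPT (36 mol%), t-BuOOH (2.5 equiv), 4 Å MS, CH2Cl2, −20 °C
Reagents that add atoms: tert-butyl hydroperoxide, CC(C)(C)OO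
Why: Sharpless asymmetric epoxidation of the primary tetrasubstituted allylic alcohol with L-(+)-DIPT adds oxygen syn to the face that makes C11 S and C8 as in the target (the same facial sense that turns (E)-hex-2-en-1-ol into its (2S,3S)-epoxy alcohol), under reagent control on every stereoisomer of racemic 15, while the same Ti/t-BuOOH system oxidises the sulfide to the sulfoxide (Kagan-type sulfoxidation) that serves as the radical leaving group in step 9.

Step 9
Reactants: 16 ethyl (2S,3R)-2-(hydroxymethyl)-6-[(3Z)-4-iodopent-3-en-1-yl]-2-methyl-5-oxo-7-(phenylsulfinyl)-1-oxaspiro[2.5]octane-6-carboxylate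
Product: 20 ethyl (2S,3S,5E,9Z)-2-(hydroxymethyl)-2,10-dimethyl-11-oxo-1-oxaspiro[2.9]dodeca-5,9-diene-6-carboxylate (ten-membered ring: C1(CO2Et)=C10 ring-cis; 4Z-enone; 8S,11S-epoxide), via vinyl radical 17 (not isolated), via alkoxyl radical 18 (not isolated), via ester radical 19 (not isolated)
Conditions: Bu3SnH (1.3 equiv, syringe pump, 8 h), Et3B (0.3 equiv)/air, PhH (0.003 M), 20 °C
Reagents that add atoms: none
Why: Proposed new method: Bu3Sn• abstracts iodine from 16 and the rapidly inverting vinyl radical 17 adds 6-exo to the C6 ketone (forming the C5–C6 bond inside six-membered ring A, which forces the C4=C5 alkene to be Z), alkoxyl radical 18 then cleaves the C1–C6 bond to the tertiary ester-stabilised radical 19 (the epoxidised C8 leaves no allylic alternative for this scission), and 19 expels PhSO• to form the C1=C10 enoate as the stable ring-cis E isomer, so no stereocentre is made and the C1, C10 and sulfur centres are erased; the closest known reactions are the Dowd–Beckwith and vinyl-radical ring expansions of 2-alkylated β-keto esters and the β-fragmentation of β-sulfinyl radicals.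

Step 10
Reactants: 20 ethyl (2S,3S,5E,9Z)-2-(hydroxymethyl)-2,10-dimethyl-11-oxo-1-oxaspiro[2.9]dodeca-5,9-diene-6-carboxylate
Product: 21 (2S,3S,5E,9Z)-2,6-bis(hydroxymethyl)-2,10-dimethyl-1-oxaspiro[2.9]dodeca-5,9-dien-11-ol (both C6-OH epimers in target locants)
Conditions: i-Bu2AlH (6 equiv), CH2Cl2, −78 °C; aq. KNaC4H4O6
Reagents that add atoms: none
Why: DIBAL reduction takes the conjugated ester to the primary allylic alcohol and, unavoidably, the enone 1,2 to the allylic alcohol (C6 epimers that are re-oxidised in step 12) at a temperature where the tetrasubstituted epoxy alcohol is inert.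

Step 11
Reactants: 21 (2S,3S,5E,9Z)-2,6-bis(hydroxymethyl)-2,10-dimethyl-1-oxaspiro[2.9]dodeca-5,9-dien-11-ol
Product: 22 (1R,10R)-1,10-epoxide of 21 (1,10:8,11-diepoxy-6,12,14-triol; C6-OH epimers)
Conditions: Ti(OiPr)4 (30 mol%), D-(−)-DIPT (36 mol%), t-BuOOH (1.2 equiv), 4 Å MS, CH2Cl2, −25 °C
Reagents that add atoms: tert-butyl hydroperoxide, CC(C)(C)OO
Why: Sharpless asymmetric epoxidation again, now with D-(−)-DIPT, which adds oxygen syn to the opposite face of the C1=C10 allylic alcohol and so sets C1 R and C10 R (cis-fused, reagent-controlled), the primary trisubstituted allylic alcohol reacting far faster than the Z-substituted secondary allylic alcohol at C6 and the tetrasubstituted epoxy alcohol being inert.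

Step 12
Reactants: 22 (1R,10R)-1,10-epoxide of 21
Product: 23 (1R,10R,8S,11S,4Z)-1,10:8,11-diepoxy-12,14-dihydroxy enone (bis-deacetyl target)
Conditions: MnO2 (20 equiv), CH2Cl2, 20 °C
Reagents that add atoms: none
Why: MnO2 oxidises only the remaining allylic alcohol at C6, the two primary alcohols now being epoxy alcohols, which restores the Z-enone and removes the C6 stereocentre.

Step 13
Reactants: 23 (1R,10R,8S,11S,4Z)-1,10:8,11-diepoxy-12,14-dihydroxy enone
Product: 24 CNP0185847.4 (12,14-diacetate)
Conditions: Ac2O (4 equiv), pyridine, DMAP (5 mol%), CH2Cl2, 0 °C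
Reagents that add atoms: acetic anhydride, CC(=O)OC(C)=O
Why: Standard acylation of the two primary alcohols under mild base that the β,γ-epoxy ketone tolerates, with no stereocentre touched.

**Compound list**
1 | methyl methacrylate | C=C(C)C(=O)OC | starting material
2 | allylmagnesium bromide | C=CC[Mg]Br | starting material
3 | 2-methylhexa-1,5-dien-3-one | C=CCC(=O)C(C)=C | intermediate
4 | 4-(prop-1-en-2-yl)hepta-1,6-dien-4-ol | C=CCC(O)(CC=C)C(C)=C | intermediate
5 | trimethyl{[2-methyl-3-(prop-2-en-1-yl)hexa-2,5-dien-1-yl]oxy}silane | C[Si](C)(C)OCC(C)=C(CC=C)CC=C | intermediate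
6 | 2-methyl-3-(prop-2-en-1-yl)hexa-2,5-dien-1-ol | OCC(C)=C(CC=C)CC=C | intermediate
7 | 3-(1-hydroxypropan-2-ylidene)pentanedial | O=CCC(CC=O)=C(C)CO | intermediate
8 | 2-(2-hydroxy-5-methyl-3,6-dihydro-2H-pyran-4-yl)acetaldehyde (racemic lactol) | O=CCC1=C(C)COC(O)C1 | intermediate
9 | ethyl diazoacetate | CCOC(=O)C=[N+]=[N-] | starting material
10 | ethyl 4-(2-hydroxy-5-methyl-3,6-dihydro-2H-pyran-4-yl)-3-oxobutanoate (racemic lactol) | CCOC(=O)CC(=O)CC1=C(C)COC(O)C1 | intermediate
11 | thionium ion: ethyl (5Z)-7-hydroxy-6-methyl-3-oxo-5-[2-(phenylsulfaniumylidene)ethyl]hept-5-enoate | CCOC(=O)CC(=O)C/C(CC=[S+]c1ccccc1)=C(\C)CO | intermediate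
12 | ethyl (4Z)-4-(1-hydroxypropan-2-ylidene)-2-oxo-6-(phenylsulfanyl)cyclohexane-1-carboxylate (racemic; C1/C6 isomers; CH2OH cis to ring C5) | CCOC(=O)C1C(=O)C/C(=C(\C)CO)CC1Sc1ccccc1 | intermediate
13 | acrolein | C=CC=O | starting material
14 | ethyl (4Z)-4-(1-hydroxypropan-2-ylidene)-2-oxo-1-(3-oxopropyl)-6-(phenylsulfanyl)cyclohexane-1-carboxylate (isomer mixture) | CCOC(=O)C1(CCC=O)C(=O)C/C(=C(\C)CO)CC1Sc1ccccc1 | intermediate
15 | ethyl (4Z)-4-(1-hydroxypropan-2-ylidene)-1-[(3Z)-4-iodopent-3-en-1-yl]-2-oxo-6-(phenylsulfanyl)cyclohexane-1-carboxylate (isomer mixture) | CCOC(=O)C1(CC/C=C(\I)C)C(=O)C/C(=C(\C)CO)CC1Sc1ccccc1 | intermediate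
16 | ethyl (2S,3R)-2-(hydroxymethyl)-6-[(3Z)-4-iodopent-3-en-1-yl]-2-methyl-5-oxo-7-(phenylsulfinyl)-1-oxaspiro[2.5]octane-6-carboxylate (isomers at C6/C7/S) | CCOC(=O)C1(CC/C=C(\I)C)C(=O)C[C@]2(CC1S(=O)c1ccccc1)O[C@@]2(C)CO | intermediate
17 | C5 vinyl radical formed from 16 by loss of iodine | CCOC(=O)C1(CCC=[C]C)C(=O)C[C@]2(CC1S(=O)c1ccccc1)O[C@@]2(C)CO | intermediate
18 | bicyclic alkoxyl radical (oxygen radical on C6 after C5–C6 bond formation) | CCOC(=O)C12CCC=C(C)C1([O])C[C@]3(CC2S(=O)c2ccccc2)O[C@@]3(C)CO | intermediate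
19 | ring-expanded tertiary C1 radical (α to CO2Et, β to the sulfinyl group) | CCOC(=O)[C]1CC/C=C(/C)C(=O)C[C@]2(CC1S(=O)c1ccccc1)O[C@@]2(C)CO | intermediate
20 | ethyl (2S,3S,5E,9Z)-2-(hydroxymethyl)-2,10-dimethyl-11-oxo-1-oxaspiro[2.9]dodeca-5,9-diene-6-carboxylate | CCOC(=O)/C1=C/C[C@@]2(CC(=O)/C(C)=C\CC1)O[C@@]2(C)CO | intermediate
21 | (2S,3S,5E,9Z)-2,6-bis(hydroxymethyl)-2,10-dimethyl-1-oxaspiro[2.9]dodeca-5,9-dien-11-ol (C6-OH epimers in target locants) | OC/C1=C/C[C@@]2(CC(O)/C(C)=C\CC1)O[C@@]2(C)CO | intermediate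
22 | (1R,10R)-1,10-epoxide of 21: 1,10:8,11-diepoxy-6,12,14-triol with 4Z-alkene (C6-OH epimers) | OC[C@]12CC/C=C(/C)C(O)C[C@]3(C[C@H]1O2)O[C@@]3(C)CO | intermediate
23 | (1R,10R,8S,11S,4Z)-1,10:8,11-diepoxy-12,14-dihydroxy-cyclodec-4-en-6-one (bis-deacetyl target) | OC[C@]12CC/C=C(/C)C(=O)C[C@]3(C[C@H]1O2)O[C@@]3(C)CO | intermediate
24 | CNP0185847.4: (4Z)-cyclodec-4-en-6-one with (1R,10R)-1,10-epoxide bearing CH2OAc on C1, CH3 on C5 and (8S,11S)-spiro-epoxide whose C11 bears CH3 and CH2OAc | CC(=O)OC[C@]12CC/C=C(/C)C(=O)C[C@]3(C[C@H]1O2)O[C@@]3(C)COC(C)=O | target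

**Total step count:** 13. **Longest linear sequence:** 13 (the route is fully linear).

**Three steps most likely to fail, each with one fallback**

Step 9 (radical ring expansion) is the most exposed: vinyl radical 17 can be reduced before it reaches the ketone, and alkoxyl radical 18 can abstract hydrogen from C9 instead of cleaving C1–C6. The fallback performs the ring expansion with polar intermediates and sets out from 15. A Nozaki–Hiyama–Kishi cyclisation (CrCl2, NiCl2 5 mol%, DMSO/THF, 20 °C) adds the vinylchromium species to the C6 ketone and gives the bicyclic tertiary alcohol F1. KN(SiMe3)2 in THF (−78 → 0 °C) then triggers retro-aldol cleavage of the C1–C6 bond, and the ester enolate loses thiophenolate by E1cB to give the ten-membered triene ester F2 with the C8=C11 alkene intact. Sharpless epoxidation of F2 with L-(+)-DIPT under the step 8 conditions comes back to the route at 20.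

Step 5 (thionium ring closure) may give O-alkylation of the enol or Knoevenagel condensation followed by aromatisation. The fallback sets out from 10, which is first converted with excess PhSH and BF3·OEt2 (CH2Cl2, −20 °C) into the open-chain bis(phenylsulfanyl) acetal F3. The thionium ion is then generated thiophilically with [Me2SSMe]BF4 in CH2Cl2 at 0 °C, one phenylsulfanyl group leaving as a disulfide, and the ring closes to 12, where the route is rejoined.

Step 8 (epoxidation with concurrent sulfoxidation) may be slow or poorly selective because the sulfoxide ties up the titanium catalyst, and the sulfoxide can be lost thermally. The fallback sets out from 15 and takes sulfur to the sulfone first: 2KHSO5·KHSO4·K2SO4 (Oxone) in MeOH/H2O at 0 °C gives the sulfone F4, leaving the tetrasubstituted alkene untouched in the absence of a ketone catalyst. Sharpless epoxidation with L-(+)-DIPT then gives the epoxy sulfone F5, and the radical ring expansion is run with Bu3SnH/AIBN in PhH at 80 °C, the ester radical expelling PhSO2• as an efficient chain carrier, to come back at 20.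

Further compounds
F1 | step 9 | ethyl 8a-hydroxy-7-(1-hydroxypropan-2-ylidene)-1-methyl-5-(phenylsulfanyl)-3,4,4a,5,6,7,8,8a-octahydronaphthalene-4a-carboxylate (CH2OH cis to C6 of the decalin; isomer mixture) | CCOC(=O)C12CCC=C(C)C1(O)C/C(CC2Sc1ccccc1)=C(\C)CO
F2 | step 9 | ethyl (1E,4E,7Z)-4-(1-hydroxypropan-2-ylidene)-7-methyl-6-oxocyclodeca-1,7-diene-1-carboxylate | CCOC(=O)/C1=C/C/C(=C(/C)CO)CC(=O)/C(C)=C\CC1
F3 | step 5 | ethyl (5Z)-7-hydroxy-6-methyl-3-oxo-5-[2,2-bis(phenylsulfanyl)ethyl]hept-5-enoate | CCOC(=O)CC(=O)C/C(CC(Sc1ccccc1)Sc1ccccc1)=C(\C)CO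
F4 | step 8 | ethyl (4Z)-4-(1-hydroxypropan-2-ylidene)-1-[(3Z)-4-iodopent-3-en-1-yl]-2-oxo-6-(phenylsulfonyl)cyclohexane-1-carboxylate (isomer mixture) | CCOC(=O)C1(CC/C=C(\I)C)C(=O)C/C(=C(\C)CO)CC1S(=O)(=O)c1ccccc1
F5 | step 8 | ethyl (2S,3R)-2-(hydroxymethyl)-6-[(3Z)-4-iodopent-3-en-1-yl]-2-methyl-5-oxo-7-(phenylsulfonyl)-1-oxaspiro[2.5]octane-6-carboxylate (isomers at C6/C7) | CCOC(=O)C1(CC/C=C(\I)C)C(=O)C[C@]2(CC1S(=O)(=O)c1ccccc1)O[C@@]2(C)CO
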